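**Retrosynthetic overview**
- 8 ⇒ 6: the furan is the only ring built and it is closed last, by forming the C7a–O1 bond (aroyl oxygen onto the arene C–H para to OMe; dehydrative, through p-quinone methide 7).
- 6 ⇒ 4 + 5: para C–H hydroxyalkylation of o-eugenol 5, which already carries the allyl, OH and OMe groups, at the acetyl carbonyl of diketone 4.
- 4 ⇒ 1 + 2: acyl Stille coupling, then enol-ether hydrolysis (through 3).
- Both benzene rings are bought.

Assumption: the target has no stereocentre and no stereogenic double bond, so the constitution drawn is the compound to be made and nothing has to be set or resolved.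

**Route**

Step 1
Reactants: 1 3,4,5-trimethoxybenzoyl chloride; 2 tributyl(1-ethoxyvinyl)stannane
Product: 4 1-(3,4,5-trimethoxyphenyl)propane-1,2-dione, via α-ethoxy enone 3 (not isolated)
Conditions: PdCl2(PPh3)2 (2 mol%), toluene, 80 °C; then 1 M HCl, THF, rt
Reagents that add atoms: water, O
Why: Stille acylation of an acid chloride with an α-alkoxyvinylstannane (an acetyl-anion equivalent) is a standard ketone synthesis, and dilute acid hydrolyses the enol ether 3 to the 1,2-diketone without touching the aryl methyl ethers.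

Step 2
Reactants: 4 1-(3,4,5-trimethoxyphenyl)propane-1,2-dione; 5 2-allyl-6-methoxyphenol (o-eugenol)
Product: 6 rac-2-hydroxy-2-(3-allyl-4-hydroxy-5-methoxyphenyl)-1-(3,4,5-trimethoxyphenyl)propan-1-one
Conditions: Sc(OTf)3 (5 mol%), CH2Cl2, −20 → 0 °C; 4 (1.5 equiv), 5 added over 2 h
Reagents that add atoms: none
Why: Lewis-acid-catalysed Friedel–Crafts hydroxyalkylation: the chelated diketone reacts at its less hindered, non-conjugated acetyl carbonyl with the only open activated position of 5 (para to OH, both ortho positions blocked), excess 4 and low temperature holding the reaction at the mono-adduct; the new carbinol centre is racemic and is erased in step 3.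

Step 3
Reactants: 6 rac-2-hydroxy-2-(3-allyl-4-hydroxy-5-methoxyphenyl)-1-(3,4,5-trimethoxyphenyl)propan-1-one
Product: 8 7-allyl-6-hydroxy-5-methoxy-3-methyl-2-(3,4,5-trimethoxyphenyl)benzofuran, via p-quinone methide 7 (not isolated)
Conditions: (PhO)2P(O)OH (10 mol%), HFIP, 0.02 M, 25 → 50 °C
Reagents that add atoms: none
Why: Proposed new method: a Brønsted acid in HFIP ionises the tertiary p-hydroxybenzylic carbinol (loss of water) to the α-acyl p-quinone methide 7, whose O-protonated form is a 1-oxapentadienyl cation (O=C–C(+)–C=C); a Nazarov-type conrotatory 4π closure (equally a five-ring conjugate addition of the aroyl oxygen to the quinone methide ring) forms the C7a–O1 bond, expected at the ring CH para to OMe because the other CH is the β-carbon of the enol-ether half and is less electrophilic, and loss of the proton from that carbon restores aromaticity and gives the benzofuran irreversibly and redox-neutrally; closest known reaction types are the Nazarov cyclisation of pentadienyl cations, the acid-triggered generation and trapping of p-quinone methides from p-hydroxybenzyl alcohols, and the FeCl3-mediated oxidative enol-O/arene ring closure of electron-rich α-aryl carbonyl compounds to benzofurans.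

**Compound list**
1 | 3,4,5-trimethoxybenzoyl chloride | COc1cc(cc(OC)c1OC)C(=O)Cl | starting material
2 | tributyl(1-ethoxyvinyl)stannane | CCCC[Sn](CCCC)(CCCC)C(=C)OCC | starting material
3 | α-ethoxy enone, 2-ethoxy-1-(3,4,5-trimethoxyphenyl)prop-2-en-1-one (not isolated) | C=C(OCC)C(=O)c1cc(OC)c(OC)c(OC)c1 | intermediate
4 | 1-(3,4,5-trimethoxyphenyl)propane-1,2-dione | CC(=O)C(=O)c1cc(OC)c(OC)c(OC)c1 | intermediate
5 | 2-allyl-6-methoxyphenol (o-eugenol) | C=CCc1cccc(OC)c1O | starting material
6 | rac-2-hydroxy-2-(3-allyl-4-hydroxy-5-methoxyphenyl)-1-(3,4,5-trimethoxyphenyl)propan-1-one (racemic, no descriptor) | C=CCc1cc(cc(OC)c1O)C(C)(O)C(=O)c1cc(OC)c(OC)c(OC)c1 | intermediate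
7 | p-quinone methide, (E)-2-allyl-6-methoxy-4-[1-oxo-1-(3,4,5-trimethoxyphenyl)propan-2-ylidene]cyclohexa-2,5-dien-1-one (not isolated; E isomer drawn, the one that can close; E and Z interconvert through the protonated form) | C/C(C(=O)c2cc(OC)c(OC)c(OC)c2)=C1/C=C(CC=C)C(=O)C(OC)=C1 | intermediate
8 | 7-allyl-6-hydroxy-5-methoxy-3-methyl-2-(3,4,5-trimethoxyphenyl)benzofuran (no stereocentre) | C=CCc1c(O)c(OC)cc2c(C)c(-c3cc(OC)c(OC)c(OC)c3)oc12 | target

**Step count**
Total steps: 3. Longest linear sequence: 3 (1 → 4 → 6 → 8).

**Steps most likely to fail**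

Step 3 (the new ring closure) is the most uncertain. The oxygen may close onto the CH next to OMe, giving the 5-allyl-6-hydroxy-7-methoxy isomer. The quinone methide 7 may also tautomerise to the 2-arylprop-2-en-1-one and stall or oligomerise, 6 may undergo an α-ketol shift before ionising, or the phenol may add to the allyl group under acid. Steps 2 and 3 are kept apart because free 5 would trap 7 faster than 7 cyclises.

The fallback is the known biomimetic oxidative cycloaddition, in which a phenol oxygen becomes O1 so the regiochemistry is fixed. It sets out from 1 and comes back to the route at 8. Compound 1 is coupled with EtMgBr (Fe(acac)3 cat., THF, −78 °C) to 1-(3,4,5-trimethoxyphenyl)propan-1-one F1. NaBH4 in MeOH reduces this to 1-(3,4,5-trimethoxyphenyl)propan-1-ol F4, and TsOH (cat.) in refluxing toluene dehydrates it to (E)-1,2,3-trimethoxy-5-(prop-1-enyl)benzene F5. Separately, bought isovanillin F6 is O-allylated (allyl bromide, K2CO3, DMF) to 3-(allyloxy)-4-methoxybenzaldehyde F7. Baeyer–Villiger oxidation with mCPBA gives 3-(allyloxy)-4-methoxyphenyl formate F8 (not isolated), and aqueous NaOH/MeOH cleaves it to 3-(allyloxy)-4-methoxyphenol F9. Oxidative [3+2] cycloaddition of F9 with F5 (PhI(OCOCF3)2, HFIP/CH2Cl2, 0 °C) gives rac-trans-6-(allyloxy)-5-methoxy-3-methyl-2-(3,4,5-trimethoxyphenyl)-2,3-dihydrobenzofuran F10, the alkene adding at the ring carbon para to the allyloxy group. DDQ in refluxing dioxane dehydrogenates it to 6-(allyloxy)-5-methoxy-3-methyl-2-(3,4,5-trimethoxyphenyl)benzofuran F11. Aromatic Claisen rearrangement (PhNEt2, 190 °C) then moves the allyl group to C7, the only free ortho position, and gives 8.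

Step 2 (hydroxyalkylation) may give the bis-aryl adduct, attack at the aroyl carbonyl, or substitution para to OMe. The fallback replaces electrophilic substitution by a site-defined aryl-metal addition. It sets out from 5 and comes back at 6. NBS (MeCN, 0 °C) brominates 5 para to OH to give 2-allyl-4-bromo-6-methoxyphenol F2. n-BuLi (2.1 equiv, THF, −78 °C) converts this to lithium 2-allyl-4-lithio-6-methoxyphenolate F3 (not isolated). F3 adds to the acetyl carbonyl of 4 at −78 °C and gives 6 after NH4Cl work-up.

Step 1 (acyl Stille coupling and hydrolysis) may suffer decarbonylation or leave tin residues that poison step 2. The fallback builds the diketone by C–C coupling followed by C–H oxidation. It sets out from 1 and comes back at 4. EtMgBr with Fe(acac)3 (3 mol%, THF, −78 °C) gives 1-(3,4,5-trimethoxyphenyl)propan-1-one F1. Riley oxidation of its α-methylene (SeO2, dioxane/H2O, 100 °C) gives 4.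

**Further compounds**
F1 | step 1 | 1-(3,4,5-trimethoxyphenyl)propan-1-one | CCC(=O)c1cc(OC)c(OC)c(OC)c1
F2 | step 2 | 2-allyl-4-bromo-6-methoxyphenol | C=CCc1cc(Br)cc(OC)c1O
F3 | step 2 | lithium 2-allyl-4-lithio-6-methoxyphenolate | [Li]c1cc(CC=C)c(O[Li])c(OC)c1
F4 | step 3 | rac-1-(3,4,5-trimethoxyphenyl)propan-1-ol | CCC(O)c1cc(OC)c(OC)c(OC)c1
F5 | step 3 | (E)-1,2,3-trimethoxy-5-(prop-1-enyl)benzene | C/C=C/c1cc(OC)c(OC)c(OC)c1
F6 | step 3 | 3-hydroxy-4-methoxybenzaldehyde (isovanillin, bought) | COc1ccc(C=O)cc1O
F7 | step 3 | 3-(allyloxy)-4-methoxybenzaldehyde | C=CCOc1cc(C=O)ccc1OC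
F8 | step 3 | 3-(allyloxy)-4-methoxyphenyl formate | C=CCOc1cc(OC=O)ccc1OC
F9 | step 3 | 3-(allyloxy)-4-methoxyphenol | C=CCOc1cc(O)ccc1OC
F10 | step 3 | rac-trans-6-(allyloxy)-5-methoxy-3-methyl-2-(3,4,5-trimethoxyphenyl)-2,3-dihydrobenzofuran (one enantiomer drawn) | C[C@@H]1c2cc(OC)c(OCC=C)cc2O[C@H]1c1cc(OC)c(OC)c(OC)c1
F11 | step 3 | 6-(allyloxy)-5-methoxy-3-methyl-2-(3,4,5-trimethoxyphenyl)benzofuran | C=CCOc1cc2oc(-c3cc(OC)c(OC)c(OC)c3)c(C)c2cc1OC
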